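The runs were generated by integration from invented constants.

**Decision first.** I decided to answer your request for a quick number with one exponent read from the two earlier runs, not with a fitted scheme. The task:

common to all: E 0.020 M

| flask | J | remark | time |
|---|---|---|---|
| beta | 0.034 M (fed, over 25 min) | run made earlier |  |
| gamma | 0.053 M (fed, over 25 min) | run made earlier |  |
| flask | 0.0240 M (fed, over 25 min) |  | 25 min |

| run | time / min | G / % | E / % |
|---|---|---|---|
| beta | 6.00 | 7 | 58 |
| beta | 12.0 | 26 | 45 |
| beta | 20.0 | 46 | 19 |
| beta | 25.0 | 69 | 0 |
| gamma | 6.00 | 11 | 54 |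
| gamma | 12.0 | 35 | 38 |
| gamma | 20.0 | 67 | 0 |
| gamma | 25.0 | 82 | 2 |

(readings scatter by 2 percentage points)

1. amount of G in percent of the E charged, at 80 s, 6.0 min and 25 min

- G is meant together with its D
- solid, in amounts per volume of the solution: E, D
- reactions considered so far: E <-> Q; Q + J -> G; D <-> G; J <-> L; 2 J -> Z
- at the start none of E is in solution

**Feed exponent.** Beta and gamma differ in their J charge, so I compared them at one time. At 12.0 min both still held solid E, 45% in beta and 38% in gamma, whereas gamma read E at 0% by 20.0 min. From the scattered readings of these two runs at 12.0 min I read 0.670, the feed exponent: the logarithm of the ratio of G in two runs at one time, over the logarithm of the ratio of their J charges, an apparent order in the feed.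

**My number.** I scaled beta down to the flask's charge of 0.0240 M with this exponent. That gave me 5.54% at 6.0 min and 54.6% at 25 min. No reading stood near 80 s, so the exponent gave me nothing there.

**Your forecast.** You gave 0.3%, 5% and 54%, on the ground that “Q stays near saturation while solid remains”. My value at 25 min stood above yours, and I kept both.

**The flask.** It gave 0.160%, 5.61% and 50.8%, which is within the margin of the forecast.

    E ⇌ Q, rate k1*(cs1 - [Q]) while solid is left; crystals form when [Q] > cs1 (solubility = 7.80 mM, k = 0.00829 s⁻¹)
    Q + J → G (k = 0.241 L mol⁻¹ s⁻¹)
    D ⇌ G, rate k3*(cs3 - [G]) while solid is left; crystals form when [G] > cs3 (solubility = 0.210 mM, k = 0.0366 s⁻¹)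
    J ⇌ L (K = 1.50, k = 0.00101 s⁻¹)
    2 J → Z (k = 0.0737 L mol⁻¹ s⁻¹)

**What parted.** With the exponent 0.670, my 54.6% at 25 min stood above the flask's 50.8%. Carried up to gamma, 0.670 gave 92.9% against 82% read at 25.0 min, and gamma had read E at 0% by 20.0 min; the flask held 15.4% of E at 25.0 min, and a reading of E at zero there would have spoken against the forecast's ground. In the flask, the midpoint of turnover up to 25 min came at 7.04 min for the dissolving of E, earlier than the 15.0 min for the path from Q + J to G. Q stood at 34.5% at 12.5 min and at 33.8% at 25.0 min.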